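The route hinges on the bond between the alkenyl-bearing bridgehead carbon of the 7-oxabicyclo[2.2.1]heptane and the neighbouring vinylic CH. An alkenyllithium that carries the butenolide as a 2-silyloxyfuran adds to a non-enolisable 4-bromo-2-silyloxy-2,6,6-trimethylcyclohexanone; the tertiary alkoxide formed lies trans-1,4 to the bromide and closes the ether bridge in the same flask. One operation thus makes the C–C bond, sets the bridgehead stereocentre, forms both oxolane rings and inverts the second bridgehead, exploiting the 1,4-relationship of the two oxygen-bound ring carbons (C1 and C4 of the bicycle). Both end groups derive from one chiral ketone, actinol; a vinylogous Mukaiyama aldol–elimination finally joins the silyloxyfuran to a C22 polyenal.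

Key step: step 5

Assumption: compounds 1, 5, 6, 14, 24 and 27 are taken as catalogue chemicals; carotenoid numbering (ring C1–C6, chain from C7; primed for the dihydroxy end) is used in the explanations.

Step 1
Reactants: 1 (4R,6R)-4-hydroxy-2,2,6-trimethylcyclohexan-1-one (actinol)
Product: 2 (4S,6R)-4-bromo-2,2,6-trimethylcyclohexan-1-one
Conditions: CBr4, PPh3, CH2Cl2, 0 → 25 °C
Reagents that add atoms: carbon tetrabromide, BrC(Br)(Br)Br
Why: Appel bromination, in which bromide displaces the alkoxyphosphonium group by SN2, so the carbinol carbon is inverted and the leaving group sits on the ring face opposite to the one the ether oxygen must later occupy.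

Step 2
Reactants: 2 (4S,6R)-4-bromo-2,2,6-trimethylcyclohexan-1-one
Product: 4 (2R,4R)-4-bromo-2,6,6-trimethyl-2-(triethylsilyloxy)cyclohexan-1-one, via triethylsilyl enol ether 3 (not isolated)
Conditions: TESOTf, Et3N, CH2Cl2, 0 °C; then mCPBA, NaHCO3, CH2Cl2, −20 °C
Reagents that add atoms: triethylsilyl trifluoromethanesulfonate, CC[Si](CC)(CC)OS(=O)(=O)C(F)(F)F; meta-chloroperbenzoic acid, OOC(=O)c1cccc(Cl)c1
Why: Rubottom oxidation, in which the ketone can enolise only toward the methine carbon, the peracid should attack the enol ether cis to the equatorial bromine because the pseudoaxial methyl of the gem-dimethyl group shields the other face, and 1,4-silyl migration in the opened siloxy-epoxide delivers the α-silyloxy ketone.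

Step 3
Reactants: 5 3-bromofuran-2(5H)-one; 6 (E)-1,2-bis(tributylstannyl)ethene
Product: 7 3-[(E)-2-(tributylstannyl)ethenyl]furan-2(5H)-one
Conditions: Pd2(dba)3 (2.5 mol%), AsPh3 (10 mol%), 6 (2.5 equiv), NMP, 40 °C
Reagents that add atoms: none
Why: Stille coupling of the α-bromobutenolide with one tin terminus of the distannane, whose excess suppresses double coupling, with retention of the E geometry.

Step 4
Reactants: 7 3-[(E)-2-(tributylstannyl)ethenyl]furan-2(5H)-one
Product: 8 tributyl{(E)-2-[2-(triisopropylsilyloxy)furan-3-yl]ethenyl}stannane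
Conditions: TIPSOTf, Et3N, CH2Cl2, 0 °C
Reagents that add atoms: triisopropylsilyl trifluoromethanesulfonate, CC(C)[Si](OS(=O)(=O)C(F)(F)F)(C(C)C)C(C)C
Why: Soft enolisation and O-silylation of the butenolide should give the aromatic 2-silyloxyfuran, which masks the lactone toward organolithium reagents and is the nucleophile of the later vinylogous aldol step.

Step 5
Reactants: 8 tributyl{(E)-2-[2-(triisopropylsilyloxy)furan-3-yl]ethenyl}stannane; 4 (2R,4R)-4-bromo-2,6,6-trimethyl-2-(triethylsilyloxy)cyclohexan-1-one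
Product: 11 triisopropyl[(3-{(E)-2-[(1R,2R,4S)-2,6,6-trimethyl-2-(triethylsilyloxy)-7-oxabicyclo[2.2.1]heptan-1-yl]ethenyl}furan-2-yl)oxy]silane, via alkenyllithium 9 (not isolated), via lithium alkoxide 10 (not isolated)
Conditions: 8, n-BuLi, THF, −78 °C; add 4, −78 → −30 °C; then HMPA, → 25 °C
Reagents that add atoms: none
Why: Tin–lithium exchange gives alkenyllithium 9, which adds to the carbonyl of 4 (no α-hydrogen, so no enolisation) to give tertiary alkoxide 10, and once HMPA loosens the lithium ion pair this oxygen displaces the secondary bromide across the ring in an intramolecular Williamson (SN2) etherification. The closest known reactions are alkenyllithium additions to 2,2,6-trisubstituted cyclohexanones and the base-induced closure of trans-4-halocyclohexanols to 7-oxabicyclo[2.2.1]heptanes. The closure is 5-exo-tet for both oxolane rings that share the new oxygen and runs through the boat conformer of 10. The alkenyl-bearing bridgehead (C6) should be set by substrate control, since 4 reacts through the chair with Br and OSiEt3 equatorial, whose two axial α-methyl groups block one carbonyl face, so the nucleophile enters cis to Br and OSiEt3 and the alkoxide ends trans to both; the CH–O bridgehead (C3) is set by inversion at the C–Br carbon. The step needs the right carbonyl face and substitution rather than elimination: the equatorial bromide has no antiperiplanar hydrogen for E2, and an alkoxide cis to bromine cannot reach the backside of C–Br, so the wrong C6 epimer cannot cyclise and is separated.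

Step 6
Reactants: 1 (4R,6R)-4-hydroxy-2,2,6-trimethylcyclohexan-1-one (actinol)
Product: 12 (4R,6R)-4-(tert-butyldimethylsilyloxy)-2,2,6-trimethylcyclohexan-1-one
Conditions: TBSCl, imidazole, DMAP (cat.), DMF, 40 °C
Reagents that add atoms: tert-butyldimethylsilyl chloride, CC(C)(C)[Si](C)(C)Cl
Why: Standard silylation of the secondary alcohol, which leaves both stereocentres untouched.

Step 7
Reactants: 12 (4R,6R)-4-(tert-butyldimethylsilyloxy)-2,2,6-trimethylcyclohexan-1-one
Product: 13 (4S)-4-(tert-butyldimethylsilyloxy)-2,6,6-trimethylcyclohex-2-en-1-one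
Conditions: IBX, DMSO/toluene, 70 °C
Reagents that add atoms: none
Why: IBX dehydrogenation of a ketone to the enone can run only toward the single enolisable α-carbon, which removes the methyl-bearing stereocentre and keeps the silyloxy centre (its descriptor changes by priority only).

Step 8
Reactants: 14 3-methylpent-1-en-4-yn-3-ol (racemic)
Product: 15 triethyl[(3-methylpent-1-en-4-yn-3-yl)oxy]silane (racemic)
Conditions: TESOTf, 2,6-lutidine, CH2Cl2, −78 → 0 °C
Reagents that add atoms: triethylsilyl trifluoromethanesulfonate, CC[Si](CC)(CC)OS(=O)(=O)C(F)(F)F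
Why: Silylation of the tertiary alcohol blocks its own allylic transposition in step 10, and the racemate suffices because this carbinol centre is destroyed in step 15.

Step 9
Reactants: 15 triethyl[(3-methylpent-1-en-4-yn-3-yl)oxy]silane; 13 (4S)-4-(tert-butyldimethylsilyloxy)-2,6,6-trimethylcyclohex-2-en-1-one
Product: 17 (4S)-4-(tert-butyldimethylsilyloxy)-2,6,6-trimethyl-1-[3-methyl-3-(triethylsilyloxy)pent-4-en-1-yn-1-yl]cyclohex-2-en-1-ol (epimers at both carbinol carbons), via lithium acetylide 16 (not isolated)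
Conditions: 15, n-BuLi, THF, −78 °C; then 13, −78 → 0 °C
Reagents that add atoms: none
Why: 1,2-Addition of a lithium acetylide to the hindered enone carbonyl, the classical way to attach the side chain to trimethylcyclohexenones; the configuration of the two new carbinol carbons is irrelevant because both are removed later.

Step 10
Reactants: 17 (4S)-4-(tert-butyldimethylsilyloxy)-2,6,6-trimethyl-1-[3-methyl-3-(triethylsilyloxy)pent-4-en-1-yn-1-yl]cyclohex-2-en-1-ol
Product: 18 (6S)-6-(tert-butyldimethylsilyloxy)-2,4,4-trimethyl-3-[3-methyl-3-(triethylsilyloxy)pent-4-en-1-yn-1-yl]cyclohex-2-en-1-one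
Conditions: pyridinium chlorochromate (C5H5NH)[CrO3Cl], NaOAc, 4 Å MS, CH2Cl2, 25 °C
Reagents that add atoms: pyridinium chlorochromate, [O-][Cr](=O)(=O)Cl.c1cc[nH+]cc1
Why: Dauben–Michno oxidative transposition, in which the tertiary allylic chromate ester shifts [3,3] within the ring allyl unit (the alkyne cannot take part) and is oxidised to the enone, placing oxygen on C4' next to the silyloxy stereocentre.

Step 11
Reactants: 18 (6S)-6-(tert-butyldimethylsilyloxy)-2,4,4-trimethyl-3-[3-methyl-3-(triethylsilyloxy)pent-4-en-1-yn-1-yl]cyclohex-2-en-1-one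
Product: 19 (1R,6S)-6-(tert-butyldimethylsilyloxy)-2,4,4-trimethyl-3-[3-methyl-3-(triethylsilyloxy)pent-4-en-1-yn-1-yl]cyclohex-2-en-1-ol
Conditions: LiBH(s-Bu)3, THF, −78 °C
Reagents that add atoms: none
Why: 1,2-Reduction by a bulky borohydride (the fully substituted β-carbon blocks conjugate reduction), with hydride attack anti to the adjacent silyloxy group (Felkin–Anh), which should give the cis-3',4'-diol monoether.

Step 12
Reactants: 19 (1R,6S)-6-(tert-butyldimethylsilyloxy)-2,4,4-trimethyl-3-[3-methyl-3-(triethylsilyloxy)pent-4-en-1-yn-1-yl]cyclohex-2-en-1-ol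
Product: 20 (3R,4S)-3,4-bis(tert-butyldimethylsilyloxy)-2,6,6-trimethyl-1-[3-methyl-3-(triethylsilyloxy)pent-4-en-1-yn-1-yl]cyclohex-1-ene
Conditions: TBSOTf, 2,6-lutidine, CH2Cl2, 0 °C
Reagents that add atoms: tert-butyldimethylsilyl trifluoromethanesulfonate, CC(C)(C)[Si](C)(C)OS(=O)(=O)C(F)(F)F
Why: Silylation of the hindered allylic alcohol with a silyl triflate protects it against ionisation in the acidic and Lewis acidic steps that follow.

Step 13
Reactants: 20 (3R,4S)-3,4-bis(tert-butyldimethylsilyloxy)-2,6,6-trimethyl-1-[3-methyl-3-(triethylsilyloxy)pent-4-en-1-yn-1-yl]cyclohex-1-ene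
Product: 21 1-[(3R,4S)-3,4-bis(tert-butyldimethylsilyloxy)-2,6,6-trimethylcyclohex-1-en-1-yl]-3-methylpent-4-en-1-yn-3-ol
Conditions: HF·pyridine, pyridine, THF, 0 °C
Reagents that add atoms: none
Why: Selective fluoride desilylation, since a triethylsilyl ether is cleaved much faster than the two hindered secondary tert-butyldimethylsilyl ethers.

Step 14
Reactants: 21 1-[(3R,4S)-3,4-bis(tert-butyldimethylsilyloxy)-2,6,6-trimethylcyclohex-1-en-1-yl]-3-methylpent-4-en-1-yn-3-ol
Product: 22 (1E)-1-[(3R,4S)-3,4-bis(tert-butyldimethylsilyloxy)-2,6,6-trimethylcyclohex-1-en-1-yl]-3-methylpenta-1,4-dien-3-ol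
Conditions: NaAlH2(OCH2CH2OMe)2, THF, 0 → 25 °C
Reagents that add atoms: none
Why: Hydroxyl-directed trans-hydroalumination of the propargylic alcohol followed by protonolysis should give only the E alkene (C7'=C8').

Step 15
Reactants: 22 (1E)-1-[(3R,4S)-3,4-bis(tert-butyldimethylsilyloxy)-2,6,6-trimethylcyclohex-1-en-1-yl]-3-methylpenta-1,4-dien-3-ol
Product: 23 {(2E,4E)-5-[(3R,4S)-3,4-bis(tert-butyldimethylsilyloxy)-2,6,6-trimethylcyclohex-1-en-1-yl]-3-methylpenta-2,4-dien-1-yl}triphenylphosphonium bromide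
Conditions: PPh3·HBr, CH2Cl2, 0 → 25 °C
Reagents that add atoms: triphenylphosphine hydrobromide, [PH+](c1ccccc1)(c1ccccc1)c1ccccc1.[Br-]
Why: Ionisation of the tertiary bis-allylic alcohol and capture of the pentadienyl cation at its unhindered terminus by PPh3 (allylic transposition, as in the classical C15 Wittig salt synthesis) should give the primary phosphonium salt with the thermodynamic E trisubstituted alkene.

Step 16
Reactants: 23 C15 phosphonium bromide; 24 (E)-4,4-dimethoxybut-2-enal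
Product: 26 (2E,4E,6E,8E)-9-[(3R,4S)-3,4-bis(tert-butyldimethylsilyloxy)-2,6,6-trimethylcyclohex-1-en-1-yl]-7-methylnona-2,4,6,8-tetraenal, via dimethyl acetal 25 (not isolated)
Conditions: NaOMe, CH2Cl2/MeOH, 0 → 25 °C; then PPTS, acetone/H2O, 25 °C; then I2 (1 mol%), CH2Cl2, daylight
Reagents that add atoms: water, O
Why: Wittig olefination of the allylic ylide with the free aldehyde of the mono-acetal, mild hydrolysis of the vinylogous acetal and iodine-catalysed equilibration of the new double bond should give the all-E tetraenal.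

Step 17
Reactants: 26 C19 tetraenal; 27 2-(triphenylphosphoranylidene)propanal
Product: 28 (2E,4E,6E,8E,10E)-11-[(3R,4S)-3,4-bis(tert-butyldimethylsilyloxy)-2,6,6-trimethylcyclohex-1-en-1-yl]-2,9-dimethylundeca-2,4,6,8,10-pentaenal
Conditions: toluene, 80 °C
Reagents that add atoms: none
Why: Wittig reaction with a stabilised formyl ylide should be E-selective and stop after one homologation, because the α-branched enal product is less reactive than 26.

Step 18
Reactants: 11 oxabicyclic silyloxyfuran; 28 C22 pentaenal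
Product: 30 tris-silyl ether of the target (triethylsilyl on the tertiary alcohol and tert-butyldimethylsilyl on both diol oxygens), via aldol triisopropylsilyl ether 29 (not isolated)
Conditions: TIPSOTf (20 mol%), i-Pr2NEt (40 mol%), CH2Cl2, −78 → −40 °C; then DBU, −40 → 25 °C
Reagents that add atoms: none
Why: Vinylogous Mukaiyama aldol reaction of the 2-silyloxyfuran at its C5 with the silyl-activated aldehyde (silicon passes to the aldol oxygen) followed by DBU-induced E1cB loss of silanolate should give the conjugated ylidenebutenolide as the thermodynamically preferred Z isomer.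

Step 19
Reactants: 30 tris-silyl ether of the target
Product: 31 CNP0216838.1 (target)
Conditions: HF·pyridine, pyridine, THF, 0 → 25 °C
Reagents that add atoms: none
Why: Buffered fluoride desilylation should cleave the three silyl ethers without touching the polyene, the enol lactone or any stereocentre.

Compound list
1 | (4R,6R)-4-hydroxy-2,2,6-trimethylcyclohexan-1-one (actinol) | O=C1[C@H](C)C[C@@H](O)CC1(C)C | starting material
2 | (4S,6R)-4-bromo-2,2,6-trimethylcyclohexan-1-one | O=C1[C@H](C)C[C@H](Br)CC1(C)C | intermediate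
3 | triethylsilyl enol ether of 2 (4-bromo-2,6,6-trimethyl-1-triethylsilyloxycyclohex-1-ene, C–Br carbon as in 2) | CC[Si](CC)(CC)OC1=C(C)C[C@H](Br)CC1(C)C | intermediate
4 | (2R,4R)-4-bromo-2,6,6-trimethyl-2-(triethylsilyloxy)cyclohexan-1-one | O=C1[C@](C)(O[Si](CC)(CC)CC)C[C@H](Br)CC1(C)C | intermediate
5 | 3-bromofuran-2(5H)-one | O=C1OCC=C1Br | starting material
6 | (E)-1,2-bis(tributylstannyl)ethene | CCCC[Sn](CCCC)(CCCC)/C=C/[Sn](CCCC)(CCCC)CCCC | starting material
7 | 3-[(E)-2-(tributylstannyl)ethenyl]furan-2(5H)-one | O=C1OCC=C1/C=C/[Sn](CCCC)(CCCC)CCCC | intermediate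
8 | tributyl{(E)-2-[2-(triisopropylsilyloxy)furan-3-yl]ethenyl}stannane | CC(C)[Si](C(C)C)(C(C)C)Oc1occc1/C=C/[Sn](CCCC)(CCCC)CCCC | intermediate
9 | (E)-2-[2-(triisopropylsilyloxy)furan-3-yl]ethenyllithium | CC(C)[Si](C(C)C)(C(C)C)Oc1occc1/C=C/[Li] | intermediate
10 | lithium alkoxide from addition of 9 to 4 (new oxygen trans to Br and to OSiEt3) | CC(C)[Si](C(C)C)(C(C)C)Oc1occc1/C=C/[C@]1(O[Li])[C@](C)(O[Si](CC)(CC)CC)C[C@H](Br)CC1(C)C | intermediate
11 | triisopropyl[(3-{(E)-2-[(1R,2R,4S)-2,6,6-trimethyl-2-(triethylsilyloxy)-7-oxabicyclo[2.2.1]heptan-1-yl]ethenyl}furan-2-yl)oxy]silane | CC(C)[Si](C(C)C)(C(C)C)Oc1occc1/C=C/[C@@]12O[C@@H](CC1(C)C)C[C@@]2(C)O[Si](CC)(CC)CC | intermediate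
12 | (4R,6R)-4-(tert-butyldimethylsilyloxy)-2,2,6-trimethylcyclohexan-1-one | O=C1[C@H](C)C[C@@H](O[Si](C)(C)C(C)(C)C)CC1(C)C | intermediate
13 | (4S)-4-(tert-butyldimethylsilyloxy)-2,6,6-trimethylcyclohex-2-en-1-one | O=C1C(C)=C[C@@H](O[Si](C)(C)C(C)(C)C)CC1(C)C | intermediate
14 | 3-methylpent-1-en-4-yn-3-ol (racemic) | C=CC(C)(O)C#C | starting material
15 | triethyl[(3-methylpent-1-en-4-yn-3-yl)oxy]silane (racemic) | C=CC(C)(O[Si](CC)(CC)CC)C#C | intermediate
16 | lithium acetylide of 15 | [Li]C#CC(C)(O[Si](CC)(CC)CC)C=C | intermediate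
17 | (4S)-4-(tert-butyldimethylsilyloxy)-2,6,6-trimethyl-1-[3-methyl-3-(triethylsilyloxy)pent-4-en-1-yn-1-yl]cyclohex-2-en-1-ol (epimers at both carbinol carbons) | C=CC(C)(O[Si](CC)(CC)CC)C#CC1(O)C(C)=C[C@@H](O[Si](C)(C)C(C)(C)C)CC1(C)C | intermediate
18 | (6S)-6-(tert-butyldimethylsilyloxy)-2,4,4-trimethyl-3-[3-methyl-3-(triethylsilyloxy)pent-4-en-1-yn-1-yl]cyclohex-2-en-1-one | C=CC(C)(O[Si](CC)(CC)CC)C#CC1=C(C)C(=O)[C@@H](O[Si](C)(C)C(C)(C)C)CC1(C)C | intermediate
19 | (1R,6S)-6-(tert-butyldimethylsilyloxy)-2,4,4-trimethyl-3-[3-methyl-3-(triethylsilyloxy)pent-4-en-1-yn-1-yl]cyclohex-2-en-1-ol | CC1=C(C#CC(C)(O[Si](CC)(CC)CC)C=C)C(C)(C)C[C@H](O[Si](C)(C)C(C)(C)C)[C@@H]1O | intermediate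
20 | (3R,4S)-3,4-bis(tert-butyldimethylsilyloxy)-2,6,6-trimethyl-1-[3-methyl-3-(triethylsilyloxy)pent-4-en-1-yn-1-yl]cyclohex-1-ene | CC1=C(C#CC(C)(O[Si](CC)(CC)CC)C=C)C(C)(C)C[C@H](O[Si](C)(C)C(C)(C)C)[C@@H]1O[Si](C)(C)C(C)(C)C | intermediate
21 | 1-[(3R,4S)-3,4-bis(tert-butyldimethylsilyloxy)-2,6,6-trimethylcyclohex-1-en-1-yl]-3-methylpent-4-en-1-yn-3-ol | CC1=C(C#CC(C)(O)C=C)C(C)(C)C[C@H](O[Si](C)(C)C(C)(C)C)[C@@H]1O[Si](C)(C)C(C)(C)C | intermediate
22 | (1E)-1-[(3R,4S)-3,4-bis(tert-butyldimethylsilyloxy)-2,6,6-trimethylcyclohex-1-en-1-yl]-3-methylpenta-1,4-dien-3-ol | CC1=C(/C=C/C(C)(O)C=C)C(C)(C)C[C@H](O[Si](C)(C)C(C)(C)C)[C@@H]1O[Si](C)(C)C(C)(C)C | intermediate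
23 | {(2E,4E)-5-[(3R,4S)-3,4-bis(tert-butyldimethylsilyloxy)-2,6,6-trimethylcyclohex-1-en-1-yl]-3-methylpenta-2,4-dien-1-yl}triphenylphosphonium bromide | CC1=C(/C=C/C(C)=C/C[P+](c2ccccc2)(c2ccccc2)c2ccccc2)C(C)(C)C[C@H](O[Si](C)(C)C(C)(C)C)[C@@H]1O[Si](C)(C)C(C)(C)C.[Br-] | intermediate
24 | (E)-4,4-dimethoxybut-2-enal | COC(OC)/C=C/C=O | starting material
25 | dimethyl acetal of 26 | CC1=C(/C=C/C(C)=C/C=C/C=C/C(OC)OC)C(C)(C)C[C@H](O[Si](C)(C)C(C)(C)C)[C@@H]1O[Si](C)(C)C(C)(C)C | intermediate
26 | (2E,4E,6E,8E)-9-[(3R,4S)-3,4-bis(tert-butyldimethylsilyloxy)-2,6,6-trimethylcyclohex-1-en-1-yl]-7-methylnona-2,4,6,8-tetraenal | CC1=C(/C=C/C(C)=C/C=C/C=C/C=O)C(C)(C)C[C@H](O[Si](C)(C)C(C)(C)C)[C@@H]1O[Si](C)(C)C(C)(C)C | intermediate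
27 | 2-(triphenylphosphoranylidene)propanal | CC(C=O)=P(c1ccccc1)(c1ccccc1)c1ccccc1 | starting material
28 | (2E,4E,6E,8E,10E)-11-[(3R,4S)-3,4-bis(tert-butyldimethylsilyloxy)-2,6,6-trimethylcyclohex-1-en-1-yl]-2,9-dimethylundeca-2,4,6,8,10-pentaenal | CC1=C(/C=C/C(C)=C/C=C/C=C/C=C(C)/C=O)C(C)(C)C[C@H](O[Si](C)(C)C(C)(C)C)[C@@H]1O[Si](C)(C)C(C)(C)C | intermediate
29 | aldol adduct of 11 and 28: butenolide with a CH(OSi(i-Pr)3)-pentaenyl group at C5 (epimers at the two new sp3 carbons) | CC1=C(/C=C/C(C)=C/C=C/C=C/C=C(C)/C(O[Si](C(C)C)(C(C)C)C(C)C)C2OC(=O)C(/C=C/[C@@]34O[C@@H](CC3(C)C)C[C@@]4(C)O[Si](CC)(CC)CC)=C2)C(C)(C)C[C@H](O[Si](C)(C)C(C)(C)C)[C@@H]1O[Si](C)(C)C(C)(C)C | intermediate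
30 | tris-silyl ether of the target (OSiEt3 on the bicycle, two OSiMe2t-Bu on the cyclohexene) | CC1=C(/C=C/C(C)=C/C=C/C=C/C=C(C)/C=C2C=C(/C=C/[C@@]34O[C@@H](CC3(C)C)C[C@@]4(C)O[Si](CC)(CC)CC)C(=O)O/2)C(C)(C)C[C@H](O[Si](C)(C)C(C)(C)C)[C@@H]1O[Si](C)(C)C(C)(C)C | intermediate
31 | (5Z)-3-{(E)-2-[(1R,2R,4S)-2-hydroxy-2,6,6-trimethyl-7-oxabicyclo[2.2.1]heptan-1-yl]ethenyl}-5-{(2E,4E,6E,8E,10E)-11-[(3R,4S)-3,4-dihydroxy-2,6,6-trimethylcyclohex-1-en-1-yl]-2,9-dimethylundeca-2,4,6,8,10-pentaen-1-ylidene}furan-2(5H)-one | CC1=C(/C=C/C(C)=C/C=C/C=C/C=C(C)/C=C2C=C(/C=C/[C@@]34O[C@@H](CC3(C)C)C[C@@]4(C)O)C(=O)O/2)C(C)(C)C[C@H](O)[C@@H]1O | target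

Total step count: 19. Longest linear sequence: 13 steps (1 → 12 → 13 → 17 → 18 → 19 → 20 → 21 → 22 → 23 → 26 → 28 → 30 → 31; steps 6, 7, 9–19).

Steps most likely to fail

Step 5. The addition to the doubly neopentyl carbonyl may be slow, so that the silyloxyfuran-bearing alkenyllithium is protonated or transfers silicon. Facial control may also erode if the ketone reacts through the alternative chair (attack anti to an axial silyloxy group), and silyl migration between the vicinal oxygens may open a fragmentation pathway. The fallback sets out from 4 and 6 and comes back at 11; it keeps the butenolide out of the organolithium step. Distannane 6 is treated with n-BuLi to give (E)-2-(tributylstannyl)ethenyllithium, which is added to 4 and cyclised under the conditions of step 5 to give tributyl{(E)-2-[(1R,2R,4S)-2,6,6-trimethyl-2-(triethylsilyloxy)-7-oxabicyclo[2.2.1]heptan-1-yl]ethenyl}stannane F4. Stille coupling of F4 with 5 (Pd2(dba)3, AsPh3, CuI, NMP) gives 3-{(E)-2-[(1R,2R,4S)-2,6,6-trimethyl-2-(triethylsilyloxy)-7-oxabicyclo[2.2.1]heptan-1-yl]ethenyl}furan-2(5H)-one F5, and TIPSOTf/Et3N converts this into 11.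

Step 2. The peracid may attack the enol ether with poor or reversed facial selectivity, the shielding by the pseudoaxial methyl group being opposed by the polar effect of the homoallylic substituent. The fallback sets out from 1 and comes back at 4; it hydroxylates before the inversion, so that the opposite facial bias becomes productive (oxygen must then enter trans to the ring oxygen substituent instead of cis to bromine). Actinol 1 is bis-silylated (excess TESOTf, Et3N) to the triethylsilyl enol ether of O-triethylsilyl actinol F1. mCPBA then gives (2R,4S)-2,6,6-trimethyl-2,4-bis(triethylsilyloxy)cyclohexan-1-one F2, and PPTS/MeOH frees the secondary alcohol to give (2R,4S)-4-hydroxy-2,6,6-trimethyl-2-(triethylsilyloxy)cyclohexan-1-one F3. CBr4/PPh3 converts F3 with inversion into 4. If neither order is selective, the epimers are separated at the stage of 4.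

Step 18. The silyl triflate may ionise the polyenal, leading to attack at vinylogous positions, isomerisation or oligomerisation of the polyene, and the Z geometry of the ylidene may be incompletely controlled. The fallback sets out from 28, uses stannane F4 from the fallback above, and comes back at 30; it needs no Lewis acid. Aldehyde 28 is homologated with lithiated trimethylsilyldiazomethane (Colvin rearrangement) to the terminal enyne (3R,4S)-3,4-bis(tert-butyldimethylsilyloxy)-1-[(1E,3E,5E,7E,9E)-3,10-dimethyldodeca-1,3,5,7,9-pentaen-11-yn-1-yl]-2,6,6-trimethylcyclohex-1-ene F6. Tandem Sonogashira coupling and 5-exo-dig lactonisation of F6 with (E)-2,3-dibromopropenoic acid (PdCl2(PPh3)2, CuI, Et3N, MeCN) gives the (5Z)-3-bromo-5-ylidenefuran-2(5H)-one F7. Stille coupling of F7 with F4 (Pd2(dba)3, AsPh3, NMP) gives 30.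

Further compounds
F1 | step 2 | triethylsilyl enol ether of O-triethylsilyl actinol (2,6,6-trimethyl-1,4-bis(triethylsilyloxy)cyclohex-1-ene, C4 as in 1) | CC[Si](CC)(CC)OC1=C(C)C[C@@H](O[Si](CC)(CC)CC)CC1(C)C
F2 | step 2 | (2R,4S)-2,6,6-trimethyl-2,4-bis(triethylsilyloxy)cyclohexan-1-one | O=C1[C@](C)(O[Si](CC)(CC)CC)C[C@@H](O[Si](CC)(CC)CC)CC1(C)C
F3 | step 2 | (2R,4S)-4-hydroxy-2,6,6-trimethyl-2-(triethylsilyloxy)cyclohexan-1-one | O=C1[C@](C)(O[Si](CC)(CC)CC)C[C@@H](O)CC1(C)C
F4 | step 5 | tributyl{(E)-2-[(1R,2R,4S)-2,6,6-trimethyl-2-(triethylsilyloxy)-7-oxabicyclo[2.2.1]heptan-1-yl]ethenyl}stannane | CCCC[Sn](CCCC)(CCCC)/C=C/[C@@]12O[C@@H](CC1(C)C)C[C@@]2(C)O[Si](CC)(CC)CC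
F5 | step 5 | 3-{(E)-2-[(1R,2R,4S)-2,6,6-trimethyl-2-(triethylsilyloxy)-7-oxabicyclo[2.2.1]heptan-1-yl]ethenyl}furan-2(5H)-one | O=C1OCC=C1/C=C/[C@@]12O[C@@H](CC1(C)C)C[C@@]2(C)O[Si](CC)(CC)CC
F6 | step 18 | (3R,4S)-3,4-bis(tert-butyldimethylsilyloxy)-1-[(1E,3E,5E,7E,9E)-3,10-dimethyldodeca-1,3,5,7,9-pentaen-11-yn-1-yl]-2,6,6-trimethylcyclohex-1-ene | CC1=C(/C=C/C(C)=C/C=C/C=C/C=C(C)/C#C)C(C)(C)C[C@H](O[Si](C)(C)C(C)(C)C)[C@@H]1O[Si](C)(C)C(C)(C)C
F7 | step 18 | (5Z)-3-bromo-5-{(2E,4E,6E,8E,10E)-11-[(3R,4S)-3,4-bis(tert-butyldimethylsilyloxy)-2,6,6-trimethylcyclohex-1-en-1-yl]-2,9-dimethylundeca-2,4,6,8,10-pentaen-1-ylidene}furan-2(5H)-one | CC1=C(/C=C/C(C)=C/C=C/C=C/C=C(C)/C=C2C=C(Br)C(=O)O/2)C(C)(C)C[C@H](O[Si](C)(C)C(C)(C)C)[C@@H]1O[Si](C)(C)C(C)(C)C
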